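**Reading a constant.** No rate constants are given, but the first readings yield one number. Take the odds of target in each run: target over the rest of the starting material that has gone. Divide by the charged ratio of partner to second substrate, then average the runs. This selectivity factor is 0.481, a reading that carries the scatter of the runs.

| flask | starting material | partner | second substrate | remark | time |
|---|---|---|---|---|---|
| birch | 0.010 M | 3 equiv | 1.3 equiv | run made earlier |  |
| elm | 0.010 M | 3 equiv | 3 equiv | run made earlier |  |
| larch | 0.020 M | 3 equiv | 2 equiv | run made earlier |  |
| flask | 0.010 M | 3.00 equiv | 2.00 equiv |  | 3.0 h |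

| run | time / min | target / % | starting material / % |
|---|---|---|---|
| birch | 3.00 | 27 | 52 |
| birch | 6.00 | 34 | 33 |
| birch | 15.0 | 44 | 9 |
| birch | 25.0 | 43 | 4 |
| birch | 50.0 | 39 | 2 |
| birch | 120 | 39 | 0 |
| elm | 3.00 | 19 | 35 |
| elm | 6.00 | 27 | 17 |
| elm | 15.0 | 30 | 2 |
| elm | 25.0 | 27 | 0 |
| elm | 50.0 | 26 | 2 |
| elm | 120 | 23 | 2 |
| larch | 3.00 | 34 | 18 |
| larch | 8.00 | 36 | 5 |
| larch | 20.0 | 34 | 2 |
| larch | 50.0 | 32 | 0 |
| larch | 120 | 28 | 1 |

(standard deviation of a reading: 1.5 percentage points)



1. when, up to 3.0 h, the flask holds most target
2. the amount of target, in percent of the starting material charged, at that time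

**Main step.** Take starting material and partner by themselves: with 3.00 equiv of partner, the flask's charge allows 100 % target.

**One more loss.** Now add the competing loss. The first odds are higher in birch than in elm, and elm has more second substrate. In the flask the charged ratio of partner to second substrate is 1.50, so the factor gives estimated odds of 0.721, which is an estimated share of 41.9 % of the starting material going to target at the start.

**The rest.** Target also declines: birch reads 44 % at 15.0 min and 39 % at 120 min. Larch has the flask's ratio, and its top reading, 36 %, is 85.9 % of that share. So you can put the flask's top near 36.0 %. Larch read that top at 8.00 min with twice the concentration, which puts the flask's top near 0.267 h.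

**The result.** The forecast, holding that the flask “should follow larch at half the speed”, gave 38 % at 0.37 h, later than this reckoning. The flask gives 37.2 % at 0.228 h.

    starting material + partner → target (k = 4.45 /M/min)
    second substrate + partner → second product (k = 0.435 /M/min)
    starting material + second substrate → cross product (k = 12.8 /M/min)
    target ⇌ isomer of the product (K = 0.645, k = 0.0291 /min)
    partner → decomposed reagent (k = 0.0118 /min)
    second substrate ⇌ dormant form (K = 2.10, k = 0.325 /min)

**Neighbouring flask.** In the flask the top is 88.8 % of the share, against the 85.9 % carried from larch. The neighbouring flask has 12.0 equiv of partner, with its other charges as in the flask. Its ratio is 6.00, so the factor 0.481 gives odds of 2.88 and a share of 74.3 %, and keeping 85.9 % of that gives 63.8 %. The top amount of target in that neighbouring flask is 65.5 %.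

The numbers in the tables come from a simulation from invented constants, and the scatter is random.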